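## The problem

Numbering used throughout: C1 ring-alkene carbon bearing the side chain, C2 alkene CH, C3 lactone α-CH, C4 lactone C=O, O5, C6 lactone O–CH, C7 CH2, C8 methyl carbinol, C9 CH beside the spiro carbon, C10 central CH, C11 spiro carbon, C12 CH2, C13 ketone, C14 CH2, C15 CHOH, C16 side-chain CH, C17 CH2, C18 ester C=O.

Three rings share C10: the cyclohexene C1=C2–C3–C10–C9–C11, the γ-lactone C3–C4–O5–C6–C10 and the cyclopentane C6–C7–C8–C9–C10. A 3-hydroxycyclopentanone (C11–C15) is spiro-fused at C11, and C1 carries the acyclic stereocentre C16. Seven of the eight stereocentres sit on this core: H6, H9 and H10 are on one face and H3 on the other, so the lactone is trans-fused to the cyclohexene and cis-fused to the cyclopentane. The C8 hydroxyl lies cis to C11, C15 is cis to H9, and the C15 hydroxyl is cis to C1. One reagent-set carbinol (C6) plus one transferable element can fix C3 and C10, and the folded tricycle can then direct C8, C9, C11 and C15. C16 is insulated from the core by the sp2 carbon C1 and needs catalyst control. The 3-hydroxycyclopentanone dehydrates or undergoes retro-aldol cleavage with base, C3–H is both α to the lactone and allylic, and the isopropenyl group tolerates neither ozone nor strong acid. The enabling feature is that C4 sits on C3 directly beside C10: with the ring alkene imagined at C9=C11, C4–C3–C10–C9=C11 is a γ,δ-unsaturated acid, and C3 is already tied to C11 through C2–C1. An oxygen on C11 therefore closes a δ-lactone (O5, C4, C3, C2, C1, C11), and the cyclohexene is the Claisen ring-contraction product of a 6-alkenyl δ-lactone. An oxygen at C1 then lets the alkene walk C9=C11 → C11=C1 → C1=C2 while C9, C11 and C1 take their carbon substituents.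

## Retrosynthesis

**C16–isopropenyl and unmasking (33 ⇒ 32 ⇒ 30 + 31).** The target 33 is the doubly silylated, ketal-protected 32 after one acidic step. Cutting the C16–isopropenyl bond leads to dienoate 30 and isopropenylboronate 31. Setting C16 last, by a rhodium-catalysed 1,4-addition, avoids carrying a doubly allylic C16–H through Lewis-acid steps and puts the only remote stereocentre under ligand control. The forward step must add 1,4 and on one face of a hindered enoate.

**C1–C16 (30 ⇒ 28 + 29; 28 ⇒ 27 ⇒ 26).** A Heck disconnection gives enol triflate 28 and methyl acrylate 29. The triflate comes from ketone 27 (the bis-silyl ether of 26), which can enolise only towards C2 because C11 is quaternary, so the C1=C2 position is secured by structure. This is preferred to adding a carbon nucleophile to the neopentyl C1 ketone and dehydrating.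

**C11–C15 (26 ⇒ 25).** An aldol cut opens the spiro ring to aldehyde 25, in which C11 is the carbon terminus of a C1=C11 silyl enol ether. The enol ether fixes which α-carbon reacts, and the C9–C8 bond blocks one face of C11. The forward reaction has to deliver C15 anti to C8 and the hydroxyl cis to C1.

**C8–C9 (25 ⇒ 24 ⇒ 23).** Aldehyde 25 is the oxidation product of alcohol 24. Cutting C8–C9 in 24 as an intramolecular ketone–ene reaction leads to methyl ketone 23 with the alkene at C9=C11 and an allylic silyl ether at C1. The ene mechanism needs the carbonyl oxygen next to the C1 hydrogen, which is exactly the C8 configuration required (hydroxyl cis to C11). A ketyl radical closure would be expected to give the opposite C8 epimer. The precursor loses a ring and two stereocentres.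

**Functional-group adjustment (23 ⇒ 22 ⇒ 20).** The methyl ketone is the Wacker product of allyl lactone 22, and 22 is the lactonised form of acid 20 after PMB removal. A terminal alkene as C8 mask is orthogonal to the C13 dioxolane and survives strong base.

**C3–C10 and the cyclohexene (20 ⇒ 17), the key cut.** Acid 20 is the [3,3] ring-contraction product of the Z-alkenyl δ-lactone 17. One pericyclic step makes the carbocycle and both C3 and C10 from a single carbinol centre (C11). A Diels–Alder route to the same ring would place the carboxyl on the wrong carbon relative to the C1 oxygen. The precursor is a monocyclic lactone with three stereocentres.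

**C9–C11 (17 ⇒ 16 ⇒ 9 + 14).** Semihydrogenation relates 17 to alkyne 16. Cutting the alkynyl–carbinol bond gives keto ester 9 and alkyne 14. The acetylide must add anti to the C1 silyloxy group (Felkin–Anh), and the alkoxide lactonises onto the benzyl ester in the same flask.

**Keto ester (9 ⇒ 7 ⇒ 4 + 6; 4 ⇒ 3 ⇒ 2 ⇒ 1; 6 ⇐ 5).** The β-keto dioxolane 9 is the ethylene glycol adduct of ynone 7, made from Weinreb amide 4 and alkyne 6 (from but-3-yn-1-ol 5). Amide 4 derives from L-glutamic acid 5-benzyl ester 1 by diazotisation (2), amidation (3) and silylation. A dioxolane at C13, rather than an alkene, keeps the C12 hydrogens unactivated for the later ene step and lets the ketone appear in the last step without ozone.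

**Alkyne (14 ⇒ 12 ⇒ 10 + 11).** The C6 carbinol comes from asymmetric allylboration of silylpropynal 10 with allylmagnesium bromide 11 via a chiral borane, giving 12, then etherification and desilylation.

## Roads not taken

**Alternative 1:** The cut is C11–C15 at the very end. An aldehyde A1, with a tetrasubstituted C11=C1 alkene already carrying the complete C16 side chain, would undergo a Me2AlCl-promoted carbonyl–ene reaction with transfer of a C2 hydrogen. This gives A2, the target as its C13 dioxolane and C8 triethylsilyl ether. The merit is real: one step would create C11, C15 and the C1=C2 alkene, and the triflate, Heck and conjugate-addition steps of the chosen plan would disappear. This road is clearly shorter in the endgame. Its weak points are structural. The ene unit has three allylic hydrogen sources (C2, C12 and the doubly allylic C16–H), and loss of the C16 hydrogen would destroy the side-chain stereocentre. The closure is a strained five-membered ene of the kind where the tether sits on the central ene carbon. A stereodefined tetrasubstituted alkene bearing C16 must also be made first. The chosen plan spends about four more steps, but the nucleophile at C11 is a regiodefined enol ether and C16 is set under ligand control.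

**Alternative 2:** The cut is C9–C11. Under K2CO3, the C1-ketone enolate of A3 (a cyclopentyl ketone tethered to a 4-hydroxy-4-methylcyclopentenone) would add through C11 to C9, giving the tricyclic diketo ester A4. This road is more convergent than the chosen one: both five-membered rings come from the chiral pool with C8 and C15 in place, and a mild base forms the six-membered ring and the spiro centre together. The weak points are four. A fully substituted enolate carbon must attack a β-carbon flanked by the quaternary C8. The Michael addition is reversible, so C9, C10 and C11 emerge under thermodynamic rather than mechanistic control. A3 is a β-silyloxy ketone with an α-hydrogen and can eliminate before it cyclises. C6 is left as a ketone that still needs reduction and a trans-lactonisation, and C3 is epimerisable throughout. Against the better convergence, the chosen plan sets C3 and C10 by a stereospecific sigmatropic shift and C8/C9 by a geometrically constrained ene reaction.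

**Alternative 3:** The cut is C8–C9. Keto lactone A5 would undergo the Me2AlCl ketone–ene reaction to give the tricyclic silyl enol ether A6. This is a sound transformation and is adopted as step 14 of the chosen route, so it is a component rather than a competitor. As the defining step of a strategy it simplifies little: A5 still contains the cyclohexene with C3, C6 and C10 in place, and their construction is left open. The triisopropylsilyl ether at C15 in A6 also cannot be removed later without destroying the enol ether. The chosen plan supplies A5's analogue 23 through the Claisen ring contraction and frees the C15 hydroxyl before the ene step. It shares with this alternative the risk over which allylic hydrogen is transferred.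

Key step: step 11

Assumption: the configuration is read from the SMILES as 3R,6R,8S,9S,10R,11R,15S,16S in the numbering above.

## Route

Abbreviations: TBS = tert-butyldimethylsilyl, TES = triethylsilyl, PMB = 4-methoxybenzyl, Ipc = isopinocampheyl, NMO = N-methylmorpholine N-oxide.

Step 1
Reactants: 1 L-glutamic acid 5-benzyl ester
Product: 2 (2S)-5-(benzyloxy)-2-hydroxy-5-oxopentanoic acid
Conditions: NaNO2, 1 M H2SO4 (aq.), 0 °C to rt
Reagents that add atoms: water, O
Why: Diazotisation of an α-amino acid with retention: the carboxylate displaces N2 to an α-lactone that water reopens (double inversion), so the future C1 keeps the S configuration; the γ-benzyl ester is known to survive these conditions.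

Step 2
Reactants: 2 (2S)-5-(benzyloxy)-2-hydroxy-5-oxopentanoic acid
Product: 3 benzyl (4S)-4-hydroxy-5-[methoxy(methyl)amino]-5-oxopentanoate
Conditions: MeNH(OMe)·HCl, EDC·HCl, HOBt, N-methylmorpholine, CH2Cl2, 0 °C to rt
Reagents that add atoms: N,O-dimethylhydroxylamine hydrochloride, CNOC.Cl
Why: Carbodiimide amide coupling to the Weinreb amide; the amine outcompetes the secondary hydroxyl, and the HOBt ester of an α-hydroxy acid should not epimerise.

Step 3
Reactants: 3 benzyl (4S)-4-hydroxy-5-[methoxy(methyl)amino]-5-oxopentanoate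
Product: 4 benzyl (4S)-4-[(tert-butyldimethylsilyl)oxy]-5-[methoxy(methyl)amino]-5-oxopentanoate
Conditions: TBSCl, imidazole, DMF, rt
Reagents that add atoms: tert-butyldimethylsilyl chloride, CC(C)(C)[Si](C)(C)Cl
Why: Standard silylation of a secondary alcohol; the non-chelating silyl ether is what later enforces Felkin–Anh addition at C11 and becomes the enol ether silyl group.

Step 4
Reactants: 5 but-3-yn-1-ol
Product: 6 1-[(but-3-yn-1-yloxy)methyl]-4-methoxybenzene
Conditions: NaH, PMBCl, Bu4NI, THF/DMF, 0 °C to rt
Reagents that add atoms: 4-methoxybenzyl chloride, COc1ccc(CCl)cc1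
Why: Williamson etherification; one equivalent of NaH deprotonates the alcohol, not the much less acidic alkyne C–H.

Step 5
Reactants: 4 benzyl (4S)-4-[(tert-butyldimethylsilyl)oxy]-5-[methoxy(methyl)amino]-5-oxopentanoate; 6 1-[(but-3-yn-1-yloxy)methyl]-4-methoxybenzene
Product: 7 benzyl (4S)-4-[(tert-butyldimethylsilyl)oxy]-9-[(4-methoxybenzyl)oxy]-5-oxonon-6-ynoate
Conditions: 6, n-BuLi, THF, −78 °C; then 4, −78 to −20 °C
Reagents that add atoms: none
Why: Acylation of a lithium acetylide by a Weinreb amide; the chelated tetrahedral intermediate stops at the ketone, and the amide reacts ahead of the benzyl ester at low temperature.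

Step 6
Reactants: 7 benzyl (4S)-4-[(tert-butyldimethylsilyl)oxy]-9-[(4-methoxybenzyl)oxy]-5-oxonon-6-ynoate
Product: 9 benzyl (4S)-4-[(tert-butyldimethylsilyl)oxy]-6-{2-[2-((4-methoxybenzyl)oxy)ethyl]-1,3-dioxolan-2-yl}-5-oxohexanoate, via hydroxyethoxy enone 8 (not isolated)
Conditions: HOCH2CH2OH (2 equiv), PBu3 (10 mol%), CH2Cl2, rt; then camphorsulfonic acid (10 mol%), rt
Reagents that add atoms: ethylene glycol, OCCO
Why: Phosphine-catalysed oxa-Michael addition of the diol to the ynone gives β-alkoxy enone 8, and acid-catalysed intramolecular conjugate addition of the pendant hydroxyl closes the dioxolane (double conjugate addition of a diol to an ynone); the ketal can form only at C13, and base-free conditions spare the α-silyloxy stereocentre and the benzyl ester.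

Step 7
Reactants: 10 3-(trimethylsilyl)prop-2-ynal; 11 allylmagnesium bromide
Product: 12 (3R)-1-(trimethylsilyl)hex-5-en-1-yn-3-ol
Conditions: (+)-Ipc2BOMe, 11, Et2O, −78 °C to rt; then 10, −78 °C; NaOH, H2O2
Reagents that add atoms: none
Why: Brown asymmetric allylboration; the B-allyl borane formed from (+)-Ipc2BOMe should deliver allyl to the Re face of the ynal through a chair transition state, setting the R carbinol that becomes C6.

Step 8
Reactants: 12 (3R)-1-(trimethylsilyl)hex-5-en-1-yn-3-ol
Product: 14 1-{[(3R)-hex-5-en-1-yn-3-yloxy]methyl}-4-methoxybenzene, via silylalkyne ether 13 (not isolated)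
Conditions: NaH, PMBCl, Bu4NI, DMF, 0 °C; then K2CO3, MeOH, rt
Reagents that add atoms: 4-methoxybenzyl chloride, COc1ccc(CCl)cc1
Why: Williamson etherification followed by methanolysis of the alkynyl C–Si bond; neither operation touches the stereocentre.

Step 9
Reactants: 9 benzyl (4S)-4-[(tert-butyldimethylsilyl)oxy]-6-{2-[2-((4-methoxybenzyl)oxy)ethyl]-1,3-dioxolan-2-yl}-5-oxohexanoate; 14 1-{[(3R)-hex-5-en-1-yn-3-yloxy]methyl}-4-methoxybenzene
Product: 16 (5S,6R)-5-[(tert-butyldimethylsilyl)oxy]-6-{(3R)-3-[(4-methoxybenzyl)oxy]hex-5-en-1-yn-1-yl}-6-({2-[2-((4-methoxybenzyl)oxy)ethyl]-1,3-dioxolan-2-yl}methyl)oxan-2-one, via hydroxy ester 15 (not isolated)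
Conditions: 14, n-BuLi, THF, −78 °C; then 9, −78 to 0 °C; aq. NH4Cl
Reagents that add atoms: none
Why: 1,2-Addition of a lithium acetylide to an α-silyloxy ketone under Felkin–Anh (non-chelation) control: the nucleophile enters anti to the C1–O bond past H1 and should give the 11R carbinol; the tertiary alkoxide then displaces benzyl oxide from the δ-ester (6-exo-trig lactonisation).

Step 10
Reactants: 16 propargylic δ-lactone (as named in step 9)
Product: 17 (5S,6R)-5-[(tert-butyldimethylsilyl)oxy]-6-{(1Z,3R)-3-[(4-methoxybenzyl)oxy]hexa-1,5-dien-1-yl}-6-({2-[2-((4-methoxybenzyl)oxy)ethyl]-1,3-dioxolan-2-yl}methyl)oxan-2-one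
Conditions: H2 (1 atm), Pd/CaCO3–Pb(OAc)2, quinoline, EtOAc, rt
Reagents that add atoms: none
Why: Lindlar semihydrogenation; syn delivery of hydrogen gives the Z alkene, and the poisoned catalyst should leave the terminal alkene and the benzylic ethers alone if uptake is stopped at one equivalent.

Step 11
Reactants: 17 Z-alkenyl δ-lactone (as named in step 10)
Product: 20 (1R,2R,5S)-5-[(tert-butyldimethylsilyl)oxy]-2-{(1R)-1-[(4-methoxybenzyl)oxy]but-3-en-1-yl}-4-({2-[2-((4-methoxybenzyl)oxy)ethyl]-1,3-dioxolan-2-yl}methyl)cyclohex-3-ene-1-carboxylic acid, via silyl ketene acetal 18 (not isolated), via trimethylsilyl ester 19 (not isolated)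
Conditions: LiN(iPr)2, THF, −78 °C; Me3SiCl–Et3N, −78 °C to rt; toluene, 90 °C; aq. NH4Cl, MeOH
Reagents that add atoms: none
Why: Ireland–Claisen ring contraction, the lactonic ester-enolate Claisen rearrangement known for 6-alkenyl δ-lactones. LiN(iPr)2 removes a C3 proton, the only acidic C–H, and Me3SiCl traps the enolate on oxygen as the cyclic ketene acetal 18, whose C3=C4 geometry is fixed by the ring. On warming, 18 undergoes the [3,3] shift in which C3 bonds to C10 while the allylic C11–O5 bond breaks and the alkene moves to C9=C11. The six-membered carbocycle C3–C2–C1–C11–C9–C10 closes by ring contraction, the new bond joining the two ends of the C3–C2–C1–C11 tether, and O5 leaves the ring to become the C4 carboxyl. The two-atom C2–C1 bridge excludes a chair, so the shift passes through a boat resembling bicyclo[2.2.2]octane. C10 is set by suprafacial transfer from the C11–O5 bond, hence by the 11R carbinol; C3 is set relative to C10 by the boat together with the Z geometry, which places H3 and H10 anti and so C4 trans to C6. No regiochemical choice exists; the tertiary allylic C–O bond lowers the barrier, and the silyl ether, dioxolane, PMB ethers and terminal alkene are inert to amide base at −78 °C. Work-up hydrolyses the silyl ester 19 to acid 20.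

Step 12
Reactants: 20 cyclohexene carboxylic acid (as named in step 11)
Product: 22 (3R,3aR,6S,7aR)-6-[(tert-butyldimethylsilyl)oxy]-5-{[2-(2-hydroxyethyl)-1,3-dioxolan-2-yl]methyl}-3-(prop-2-en-1-yl)-3a,6,7,7a-tetrahydro-2-benzofuran-1(3H)-one, via dihydroxy acid 21 (not isolated)
Conditions: DDQ (2.5 equiv), CH2Cl2/pH 7 buffer, 0 °C to rt; then camphorsulfonic acid (5 mol%), CH2Cl2, rt
Reagents that add atoms: none
Why: Oxidative cleavage of both PMB ethers by DDQ, then acid-catalysed γ-lactonisation of the C6 hydroxyl onto the C4 acid with retention at C6; only this hydroxyl can reach the carboxyl in a five-membered ring, and the trans-diequatorial arrangement should allow the trans-fused lactone.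

Step 13
Reactants: 22 allyl lactone (as named in step 12)
Product: 23 (3R,3aR,6S,7aR)-6-[(tert-butyldimethylsilyl)oxy]-5-{[2-(2-hydroxyethyl)-1,3-dioxolan-2-yl]methyl}-3-(2-oxopropyl)-3a,6,7,7a-tetrahydro-2-benzofuran-1(3H)-one
Conditions: PdCl2 (20 mol%), CuCl, O2 (1 atm), DMF/H2O 7:1, rt
Reagents that add atoms: water, O
Why: Tsuji–Wacker oxidation: Markovnikov hydroxypalladation by divalent palladium of the only monosubstituted alkene gives the methyl ketone; the trisubstituted ring alkene is inert, and the free alcohol, silyl ether and dioxolane are tolerated.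

Step 14
Reactants: 23 methyl ketone lactone (as named in step 13)
Product: 24 tricyclic C1=C11 tert-butyldimethylsilyl enol ether with C8 methyl carbinol, C11 bearing the [2-(2-hydroxyethyl)-1,3-dioxolan-2-yl]methyl group (3R,6R,8S,9S,10R, target numbering)
Conditions: Me2AlCl (3 equiv), CH2Cl2, −78 to −20 °C; aq. KNaC4H4O6
Reagents that add atoms: none
Why: Lewis acid-promoted intramolecular carbonyl–ene reaction (type 1, five-membered ring): the aluminium-bound C8 ketone bonds to C9 on the face carrying the C6 arm while its oxygen takes the axial C1 hydrogen on the same face through a six-membered transition state; this geometry places the C8 oxygen cis to C11 (8S) and H9 cis to H10 (9S) and leaves the C11=C1 silyl enol ether, the C12 hydrogens being deactivated by the adjacent ketal and further from the carbonyl oxygen.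

Step 15
Reactants: 24 tricyclic silyl enol ether diol (as named in step 14)
Product: 25 the corresponding C15 aldehyde (3R,6R,8S,9S,10R)
Conditions: Pr4N[RuO4] (5 mol%), NMO, 4 Å MS, CH2Cl2, 0 °C
Reagents that add atoms: none
Why: Ley–Griffith oxidation of the primary alcohol; the tertiary alcohol cannot be oxidised, and the neutral medium should preserve the silyl enol ether.

Step 16
Reactants: 25 silyl enol ether aldehyde (as named in step 15)
Product: 26 tetracyclic C1 ketone with C11 spiro-fused to the cyclopentane bearing the C13 dioxolane and the free C15 hydroxyl, C8 hydroxyl free (3R,6R,8S,9S,10R,11S,15S; C11 descriptor changes by priority only)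
Conditions: Me2AlCl (2.5 equiv), CH2Cl2, −78 °C; aq. KNaC4H4O6
Reagents that add atoms: none
Why: Intramolecular Mukaiyama aldol addition closing the five-membered ring: the first equivalent of Me2AlCl caps the C8 hydroxyl and the second activates the aldehyde, chelated to a ketal oxygen; C15 should attack C11 on the face opposite the C9–C8 bond (C15 cis to H9), and the aluminium-bound oxygen should sit over the flat C1 side and not under H9, giving the hydroxyl cis to C1 (15S).

Step 17
Reactants: 26 spiro hydroxy ketone (as named in step 16)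
Product: 27 C8,C15-bis(triethylsilyl) ether of 26
Conditions: TESOTf (3 equiv), 2,6-lutidine, CH2Cl2, −78 to 0 °C
Reagents that add atoms: triethylsilyl trifluoromethanesulfonate, CC[Si](CC)(CC)OS(=O)(=O)C(F)(F)F
Why: Silyl triflate silylation of a tertiary and a neopentyl secondary alcohol; capping C15–O blocks retro-aldol cleavage in the next, basic step.

Step 18
Reactants: 27 bis-silyl ether ketone (as named in step 17)
Product: 28 C1 enol triflate with the alkene at C1=C2 (3S by priority change,6R,8S,9S,10R,11S,15S)
Conditions: KN(SiMe3)2 (1.2 equiv), THF, −78 °C; PhNTf2, −78 to 0 °C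
Reagents that add atoms: N-phenylbis(trifluoromethanesulfonimide), O=S(=O)(N(c1ccccc1)S(=O)(=O)C(F)(F)F)C(F)(F)F
Why: Kinetic enolate O-triflation; C11 is quaternary, so the ketone can enolise only towards C2, and the ketone α-hydrogen is more acidic than the lactone α-hydrogen at C3.

Step 19
Reactants: 28 enol triflate (as named in step 18); 29 methyl acrylate
Product: 30 methyl (E)-3-(C1-yl)acrylate, the C1=C2/C16=C17 dienoate of the protected tetracycle
Conditions: 29 (5 equiv), Pd(OAc)2 (10 mol%), PPh3 (20 mol%), KOAc, DMF, 50 °C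
Reagents that add atoms: none
Why: Mizoroki–Heck coupling of an enol triflate: oxidative addition to zerovalent palladium, syn carbopalladation of the acrylate and syn β-hydride elimination give the E dienoate; acetate is a mild enough base to leave the C3 stereocentre alone.

Step 20
Reactants: 30 dienoate (as named in step 19); 31 isopropenylboronic acid pinacol ester
Product: 32 the target as its C13 dioxolane and C8,C15-bis(triethylsilyl) ether (3R,6R,8S,9S,10R,11R,15S,16S)
Conditions: 31 (4 equiv), [Rh(OH)((R)-binap)]2 (5 mol%), 1,4-dioxane/H2O 10:1, 50 °C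
Reagents that add atoms: none
Why: Hayashi–Miyaura asymmetric 1,4-addition: transmetalation gives an isopropenyl–rhodium species that inserts the C16=C17 bond, and water protonates the oxa-π-allyl; the substituted δ-carbon C2 should direct monovalent rhodium to 1,4- rather than 1,6-addition, and the (R)-binap complex is expected to add to the α-Re face of the E enoate, giving 16S, in a medium free of added base.

Step 21
Reactants: 32 protected target (as named in step 20)
Product: 33 CNP0255095.1
Conditions: 1 M HCl (aq.)/THF 1:3, 0 °C to rt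
Reagents that add atoms: water, O
Why: Acid hydrolysis removes both triethylsilyl ethers and the dioxolane in one operation; dilute acid at room temperature should neither dehydrate the β-hydroxy ketone nor isomerise the isopropenyl group.

## Compound list

1 | L-glutamic acid 5-benzyl ester | N[C@@H](CCC(=O)OCc1ccccc1)C(=O)O | starting material
2 | (2S)-5-(benzyloxy)-2-hydroxy-5-oxopentanoic acid | O[C@@H](CCC(=O)OCc1ccccc1)C(=O)O | intermediate
3 | benzyl (4S)-4-hydroxy-5-[methoxy(methyl)amino]-5-oxopentanoate | CON(C)C(=O)[C@@H](O)CCC(=O)OCc1ccccc1 | intermediate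
4 | benzyl (4S)-4-[(tert-butyldimethylsilyl)oxy]-5-[methoxy(methyl)amino]-5-oxopentanoate | CON(C)C(=O)[C@@H](O[Si](C)(C)C(C)(C)C)CCC(=O)OCc1ccccc1 | intermediate
5 | but-3-yn-1-ol | C#CCCO | starting material
6 | 1-[(but-3-yn-1-yloxy)methyl]-4-methoxybenzene | C#CCCOCc1ccc(OC)cc1 | intermediate
7 | benzyl (4S)-4-[(tert-butyldimethylsilyl)oxy]-9-[(4-methoxybenzyl)oxy]-5-oxonon-6-ynoate | O=C(OCc1ccccc1)CC[C@H](O[Si](C)(C)C(C)(C)C)C(=O)C#CCCOCc1ccc(OC)cc1 | intermediate
8 | benzyl (4S,6E)-4-[(tert-butyldimethylsilyl)oxy]-7-(2-hydroxyethoxy)-9-[(4-methoxybenzyl)oxy]-5-oxonon-6-enoate | O=C(OCc1ccccc1)CC[C@H](O[Si](C)(C)C(C)(C)C)C(=O)/C=C(\CCOCc1ccc(OC)cc1)OCCO | intermediate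
9 | benzyl (4S)-4-[(tert-butyldimethylsilyl)oxy]-6-{2-[2-((4-methoxybenzyl)oxy)ethyl]-1,3-dioxolan-2-yl}-5-oxohexanoate | O=C(OCc1ccccc1)CC[C@H](O[Si](C)(C)C(C)(C)C)C(=O)CC1(CCOCc2ccc(OC)cc2)OCCO1 | intermediate
10 | 3-(trimethylsilyl)prop-2-ynal | C[Si](C)(C)C#CC=O | starting material
11 | allylmagnesium bromide | C=CC[Mg]Br | starting material
12 | (3R)-1-(trimethylsilyl)hex-5-en-1-yn-3-ol | C=CC[C@@H](O)C#C[Si](C)(C)C | intermediate
13 | [(3R)-3-[(4-methoxybenzyl)oxy]hex-5-en-1-yn-1-yl]trimethylsilane | C=CC[C@@H](OCc1ccc(OC)cc1)C#C[Si](C)(C)C | intermediate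
14 | 1-{[(3R)-hex-5-en-1-yn-3-yloxy]methyl}-4-methoxybenzene | C=CC[C@@H](OCc1ccc(OC)cc1)C#C | intermediate
15 | benzyl (4S,5R)-4-[(tert-butyldimethylsilyl)oxy]-5-hydroxy-8-[(4-methoxybenzyl)oxy]-5-({2-[2-((4-methoxybenzyl)oxy)ethyl]-1,3-dioxolan-2-yl}methyl)undec-10-en-6-ynoate (8R) | O=C(OCc1ccccc1)CC[C@H](O[Si](C)(C)C(C)(C)C)[C@@](O)(CC1(CCOCc2ccc(OC)cc2)OCCO1)C#C[C@H](OCc1ccc(OC)cc1)CC=C | intermediate
16 | (5S,6R)-5-[(tert-butyldimethylsilyl)oxy]-6-{(3R)-3-[(4-methoxybenzyl)oxy]hex-5-en-1-yn-1-yl}-6-({2-[2-((4-methoxybenzyl)oxy)ethyl]-1,3-dioxolan-2-yl}methyl)oxan-2-one | O=C1CC[C@H](O[Si](C)(C)C(C)(C)C)[C@@](CC2(CCOCc3ccc(OC)cc3)OCCO2)(C#C[C@H](OCc2ccc(OC)cc2)CC=C)O1 | intermediate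
17 | (5S,6R)-5-[(tert-butyldimethylsilyl)oxy]-6-{(1Z,3R)-3-[(4-methoxybenzyl)oxy]hexa-1,5-dien-1-yl}-6-({2-[2-((4-methoxybenzyl)oxy)ethyl]-1,3-dioxolan-2-yl}methyl)oxan-2-one | O=C1CC[C@H](O[Si](C)(C)C(C)(C)C)[C@@](CC2(CCOCc3ccc(OC)cc3)OCCO2)(/C=C\[C@H](OCc2ccc(OC)cc2)CC=C)O1 | intermediate
18 | trimethylsilyl ketene acetal of 17 (6-trimethylsilyloxy-3,4-dihydro-2H-pyran; C1 S, C11 R) | C[Si](C)(C)OC1=CC[C@H](O[Si](C)(C)C(C)(C)C)[C@@](CC2(CCOCc3ccc(OC)cc3)OCCO2)(/C=C\[C@H](OCc2ccc(OC)cc2)CC=C)O1 | intermediate
19 | trimethylsilyl ester of acid 20 | C[Si](C)(C)OC(=O)[C@@H]1C[C@H](O[Si](C)(C)C(C)(C)C)C(CC2(CCOCc3ccc(OC)cc3)OCCO2)=C[C@H]1[C@H](OCc1ccc(OC)cc1)CC=C | intermediate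
20 | (1R,2R,5S)-5-[(tert-butyldimethylsilyl)oxy]-2-{(1R)-1-[(4-methoxybenzyl)oxy]but-3-en-1-yl}-4-({2-[2-((4-methoxybenzyl)oxy)ethyl]-1,3-dioxolan-2-yl}methyl)cyclohex-3-ene-1-carboxylic acid | OC(=O)[C@@H]1C[C@H](O[Si](C)(C)C(C)(C)C)C(CC2(CCOCc3ccc(OC)cc3)OCCO2)=C[C@H]1[C@H](OCc1ccc(OC)cc1)CC=C | intermediate
21 | (1R,2R,5S)-5-[(tert-butyldimethylsilyl)oxy]-2-[(1R)-1-hydroxybut-3-en-1-yl]-4-{[2-(2-hydroxyethyl)-1,3-dioxolan-2-yl]methyl}cyclohex-3-ene-1-carboxylic acid | OC(=O)[C@@H]1C[C@H](O[Si](C)(C)C(C)(C)C)C(CC2(CCO)OCCO2)=C[C@H]1[C@H](O)CC=C | intermediate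
22 | (3R,3aR,6S,7aR)-6-[(tert-butyldimethylsilyl)oxy]-5-{[2-(2-hydroxyethyl)-1,3-dioxolan-2-yl]methyl}-3-(prop-2-en-1-yl)-3a,6,7,7a-tetrahydro-2-benzofuran-1(3H)-one | O=C1O[C@H](CC=C)[C@@H]2C=C(CC3(CCO)OCCO3)[C@@H](O[Si](C)(C)C(C)(C)C)C[C@@H]12 | intermediate
23 | (3R,3aR,6S,7aR)-6-[(tert-butyldimethylsilyl)oxy]-5-{[2-(2-hydroxyethyl)-1,3-dioxolan-2-yl]methyl}-3-(2-oxopropyl)-3a,6,7,7a-tetrahydro-2-benzofuran-1(3H)-one | O=C1O[C@H](CC(C)=O)[C@@H]2C=C(CC3(CCO)OCCO3)[C@@H](O[Si](C)(C)C(C)(C)C)C[C@@H]12 | intermediate
24 | tricyclic lactone carbinol, C1=C11 tert-butyldimethylsilyl enol ether, C11 bearing [2-(2-hydroxyethyl)-1,3-dioxolan-2-yl]methyl (3R,6R,8S,9S,10R) | O=C1O[C@@H]2C[C@](C)(O)[C@@H]3C(CC4(CCO)OCCO4)=C(O[Si](C)(C)C(C)(C)C)C[C@@H]1[C@H]23 | intermediate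
25 | C15 aldehyde of 24 (3R,6R,8S,9S,10R) | O=C1O[C@@H]2C[C@](C)(O)[C@@H]3C(CC4(CC=O)OCCO4)=C(O[Si](C)(C)C(C)(C)C)C[C@@H]1[C@H]23 | intermediate
26 | tetracyclic C1 ketone, C11 spiro, C13 dioxolane, C15 and C8 hydroxyls free (3R,6R,8S,9S,10R,11S,15S) | O=C1C[C@H]2C(=O)O[C@@H]3C[C@](C)(O)[C@@H]([C@@H]32)[C@]14CC5(C[C@@H]4O)OCCO5 | intermediate
27 | C8,C15-bis(triethylsilyl) ether of 26 | O=C1C[C@H]2C(=O)O[C@@H]3C[C@](C)(O[Si](CC)(CC)CC)[C@@H]([C@@H]32)[C@]14CC5(C[C@@H]4O[Si](CC)(CC)CC)OCCO5 | intermediate
28 | C1 enol triflate of 27 (alkene C1=C2) | O=S(=O)(OC1=C[C@H]2C(=O)O[C@@H]3C[C@](C)(O[Si](CC)(CC)CC)[C@@H]([C@@H]32)[C@]14CC5(C[C@@H]4O[Si](CC)(CC)CC)OCCO5)C(F)(F)F | intermediate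
29 | methyl acrylate | C=CC(=O)OC | starting material
30 | methyl (E)-dienoate: C1 of the protected tetracycle bearing (E)-CH=CH–CO2Me | COC(=O)/C=C/C1=C[C@H]2C(=O)O[C@@H]3C[C@](C)(O[Si](CC)(CC)CC)[C@@H]([C@@H]32)[C@]14CC5(C[C@@H]4O[Si](CC)(CC)CC)OCCO5 | intermediate
31 | isopropenylboronic acid pinacol ester | C=C(C)B1OC(C)(C)C(C)(C)O1 | starting material
32 | target as C13 dioxolane and C8,C15-bis(triethylsilyl) ether (3R,6R,8S,9S,10R,11R,15S,16S) | C=C(C)[C@H](CC(=O)OC)C1=C[C@H]2C(=O)O[C@@H]3C[C@](C)(O[Si](CC)(CC)CC)[C@@H]([C@@H]32)[C@]14CC5(C[C@@H]4O[Si](CC)(CC)CC)OCCO5 | intermediate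
33 | CNP0255095.1 | C=C(C)[C@H](CC(=O)OC)C1=C[C@H]2C(=O)O[C@@H]3C[C@](C)(O)[C@@H]([C@@H]32)[C@]12CC(=O)C[C@@H]2O | target

## Step count and risk

Total: 21 steps. Longest linear sequence: 18 steps (1 → 2 → 3 → 4 → 7 → 9 → 16 → 17 → 20 → 22 → 23 → 24 → 25 → 26 → 27 → 28 → 30 → 32 → 33). Side branches: 5 → 6 (one step) and 10 → 12 → 14 (two steps).

**Step 11 (key step).** The boat must hold the C6 substituent of the Z alkene over the C2 methylene. If this strain slows the shift, the silyl ketene acetal may be lost at the higher temperature by ionisation of the tertiary allylic C–O bond with elimination, or by desilylation back to 17. The fallback keeps the same bond and ring but runs the shift in the allyl vinyl ether series, without base or ketene acetal. It sets out from 17 and returns at 20. Reduction with iBu2AlH (CH2Cl2, −78 °C) would give the lactol F1. Mesylation and elimination (MsCl, Et3N) would give the 6-alkenyl-3,4-dihydro-2H-pyran F2. Heating F2 in xylene at 150–180 °C should bring about the thermal Claisen ring contraction of a 2-alkenyl dihydropyran to the cyclohexene carbaldehyde F3, through the same boat and with the same stereochemical outcome, and the α-formyl centre can settle trans. Pinnick oxidation (NaClO2, NaH2PO4, 2-methylbut-2-ene) would then give 20.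

**Step 16.** An open transition state may give poor control of the C15 configuration, or the enol ether may be protodesilylated before it reacts. The fallback replaces it by a chelated metal-enolate aldol, from 24 back to 26. N-Bromosuccinimide (THF, −78 °C) would convert the silyl enol ether into the α-bromo ketone F4. Oxidation with Pr4N[RuO4]/NMO would give the bromo keto aldehyde F5. SmI2 (THF, −78 °C) would then generate the trivalent samarium enolate at C11 for an intramolecular Reformatsky-type aldol, in which samarium bridges the enolate and aldehyde oxygens and so places the C15 hydroxyl cis to C1, giving 26.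

**Step 14.** The ene reaction may take its hydrogen from C12 instead of C1, giving an exocyclic alkene, or the aluminium Lewis acid may open the dioxolane or divert to stepwise Prins products. The fallback sets out from 23 and returns at 26, making the C8–C9 bond reductively and fixing the enolate position by halogenation. HF·pyridine would remove the C1 silyl group to give the allylic alcohol F6. MnO2 would oxidise only the allylic alcohol, to the enone F7. SmI2 (THF, t-BuOH, −78 °C) should effect ketyl–olefin cyclisation onto C9 and give the hydroxy ketone F8. The uncertain point is the C8 configuration, which relies on samarium bridging the ketyl and enone oxygens. Bromination of F8 at the more substituted α-carbon (PhNMe3Br3) would give the bromo ketone F4, which is carried to 26 as described for step 16.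

**Step 20.** Insertion at the hindered C16 may be slow, so that protodeboronation or 1,6-addition competes, and the catalyst may be mismatched with the substrate's own facial bias. The fallback runs from 28 back to 32 and builds C16 by a sigmatropic shift. Stille coupling of 28 with (E)-2-methyl-3-(tributylstannyl)prop-2-en-1-ol (Pd(PPh3)4, LiCl, CuI, DMF) would give the dienol F9. Johnson–Claisen rearrangement of F9 (MeC(OMe)3, cat. EtCO2H, 110 °C) would form the C16–C17 bond and the isopropenyl group together, giving 32 directly. Face selection at C16 would then rest on the spiro ring flanking the diene, and the C16 epimers would have to be separated.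

**Step 6.** The ring-closing second conjugate addition may stall at 8, or the acid may begin to ketalise C11 or loosen the silyl ether. The fallback builds the same β-keto ketal by aldol chemistry, from 4 back to 9. Cp2Zr(H)Cl would reduce the Weinreb amide to the aldehyde F10. The lithium enolate of 4-[(4-methoxybenzyl)oxy]butan-2-one (LiN(iPr)2, THF, −78 °C, cold quench) would add to give the aldol F11. Ketalisation under Noyori conditions (Me3SiOCH2CH2OSiMe3, cat. Me3SiOTf, CH2Cl2, −78 °C) would give the hydroxy ketal F12, and Dess–Martin oxidation of the C11 carbinol would give 9.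

## Further compounds

F1 | step 11 | lactol from 17: (5S,6R)-5-[(tert-butyldimethylsilyl)oxy]-6-{(1Z,3R)-3-[(4-methoxybenzyl)oxy]hexa-1,5-dien-1-yl}-6-({2-[2-((4-methoxybenzyl)oxy)ethyl]-1,3-dioxolan-2-yl}methyl)oxan-2-ol (anomeric mixture) | OC1CC[C@H](O[Si](C)(C)C(C)(C)C)[C@@](CC2(CCOCc3ccc(OC)cc3)OCCO2)(/C=C\[C@H](OCc2ccc(OC)cc2)CC=C)O1
F2 | step 11 | 6-alkenyl-3,4-dihydro-2H-pyran from F1 (C1 S, C11 R) | C1=CC[C@H](O[Si](C)(C)C(C)(C)C)[C@@](CC2(CCOCc3ccc(OC)cc3)OCCO2)(/C=C\[C@H](OCc2ccc(OC)cc2)CC=C)O1
F3 | step 11 | (1R,2R,5S)-5-[(tert-butyldimethylsilyl)oxy]-2-{(1R)-1-[(4-methoxybenzyl)oxy]but-3-en-1-yl}-4-({2-[2-((4-methoxybenzyl)oxy)ethyl]-1,3-dioxolan-2-yl}methyl)cyclohex-3-ene-1-carbaldehyde | O=C[C@@H]1C[C@H](O[Si](C)(C)C(C)(C)C)C(CC2(CCOCc3ccc(OC)cc3)OCCO2)=C[C@H]1[C@H](OCc1ccc(OC)cc1)CC=C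
F4 | step 16 | C11 bromo C1 ketone of the tricyclic lactone carbinol, C15 and C8 hydroxyls free | O=C1O[C@@H]2C[C@](C)(O)[C@@H]3[C@](Br)(CC4(CCO)OCCO4)C(=O)C[C@@H]1[C@H]23
F5 | step 16 | C15 aldehyde of F4 | O=C1O[C@@H]2C[C@](C)(O)[C@@H]3[C@](Br)(CC4(CC=O)OCCO4)C(=O)C[C@@H]1[C@H]23
F6 | step 14 | C1 allylic alcohol from 23 | O=C1O[C@H](CC(C)=O)[C@@H]2C=C(CC3(CCO)OCCO3)[C@@H](O)C[C@@H]12
F7 | step 14 | C1 enone (C11=C9) from F6 | O=C1O[C@H](CC(C)=O)[C@@H]2C=C(CC3(CCO)OCCO3)C(=O)C[C@@H]12
F8 | step 14 | tricyclic C1 ketone with C11–H and C8 methyl carbinol | O=C1O[C@@H]2C[C@](C)(O)[C@@H]3[C@H](CC4(CCO)OCCO4)C(=O)C[C@@H]1[C@H]23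
F9 | step 20 | (E)-dienol: C1 of the protected tetracycle bearing (E)-CH=C(CH3)CH2OH | OC/C(C)=C/C1=C[C@H]2C(=O)O[C@@H]3C[C@](C)(O[Si](CC)(CC)CC)[C@@H]([C@@H]32)[C@]14CC5(C[C@@H]4O[Si](CC)(CC)CC)OCCO5
F10 | step 6 | benzyl (4S)-4-[(tert-butyldimethylsilyl)oxy]-5-oxopentanoate | O=C[C@@H](O[Si](C)(C)C(C)(C)C)CCC(=O)OCc1ccccc1
F11 | step 6 | benzyl (4S,5R)-4-[(tert-butyldimethylsilyl)oxy]-5-hydroxy-9-[(4-methoxybenzyl)oxy]-7-oxononanoate (Felkin isomer) | O=C(OCc1ccccc1)CC[C@H](O[Si](C)(C)C(C)(C)C)[C@H](O)CC(=O)CCOCc1ccc(OC)cc1
F12 | step 6 | benzyl (4S,5R)-4-[(tert-butyldimethylsilyl)oxy]-5-hydroxy-6-{2-[2-((4-methoxybenzyl)oxy)ethyl]-1,3-dioxolan-2-yl}hexanoate | O=C(OCc1ccccc1)CC[C@H](O[Si](C)(C)C(C)(C)C)[C@H](O)CC1(CCOCc2ccc(OC)cc2)OCCO1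
A1 | alternative 1 | C15 aldehyde with tetrasubstituted C11=C1 alkene carrying the complete C16 side chain, C8 triethylsilyl ether, C13 dioxolane | C=C(C)[C@H](CC(=O)OC)C1=C(CC5(OCCO5)CC=O)[C@@H]2[C@@H]3[C@@H](C1)C(=O)O[C@@H]3C[C@]2(C)O[Si](CC)(CC)CC
A2 | alternative 1 | target as its C13 dioxolane and C8 triethylsilyl ether | C=C(C)[C@H](CC(=O)OC)C1=C[C@H]2C(=O)O[C@@H]3C[C@](C)(O[Si](CC)(CC)CC)[C@@H]([C@@H]32)[C@]14CC5(OCCO5)C[C@@H]4O
A3 | alternative 2 | Michael precursor: cyclopentyl ketone tethered through C2–C3 to a 4-hydroxy-4-methylcyclopent-2-enone | COC(=O)[C@H](CC(=O)[C@H]1CC2(OCCO2)C[C@@H]1O[Si](C)(C)C(C)(C)C)C1=C[C@@](C)(O)CC1=O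
A4 | alternative 2 | tricyclic diketo ester | COC(=O)[C@@H]1CC(=O)[C@@]2(CC3(OCCO3)C[C@@H]2O[Si](C)(C)C(C)(C)C)[C@@H]4[C@H]1C(=O)C[C@]4(C)O
A5 | alternative 3 | keto lactone with C9=C11 alkene, C1 tert-butyldimethylsilyl ether and C15 triisopropylsilyl ether | O=C1O[C@H](CC(C)=O)[C@@H]2C=C(CC3(CCO[Si](C(C)C)(C(C)C)C(C)C)OCCO3)[C@@H](O[Si](C)(C)C(C)(C)C)C[C@@H]12
A6 | alternative 3 | tricyclic lactone carbinol with a C1 silyl enol ether | CC(C)(C)[Si](C)(C)OC1=C(CC5(OCCO5)CCO[Si](C(C)C)(C(C)C)C(C)C)[C@@H]2[C@@H]3[C@@H](C1)C(=O)O[C@@H]3C[C@]2(C)O
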